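Begin with the straightest line you can draw: side product A against time, as a fraction of the charge.

| flask | starting material | partner | remark | time |
|---|---|---|---|---|
| east | 0.020 M | 2 equiv | run made earlier |  |
| north-west | 0.020 M | 1 equiv | run made earlier |  |
| north | 0.020 M | 4 equiv | run made earlier |  |
| oak | 0.020 M | 2.00 equiv (fed, over 9.60 min) | a stirred flask in which partner is dosed at a steady rate over 9.60 min without added volume, worked up at 12 min | 12 min |
| cedar | 0.020 M | 2.00 equiv | everything together in a closed stirred flask, run for 12 min | 12 min |
| larch | 0.020 M (fed, over 9.60 min) | 2.00 equiv | all but starting material at the start; starting material goes in evenly over 9.60 min, the run ends at 12 min | 12 min |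
| maple | 0.020 M | 2.00 equiv | a single well-mixed tank run continuously and read at steady state, 12 min in it on average |  |

- east (time / min: target / %, side product A / %): 1.33: 5.3, 2.7; 3.00: 7.5, 5.4; 4.00: 8.1, 9.1; 6.00: 13.4, 11.3; 8.00: 14.7, 15.3
- north-west (time / min: target / %, side product A / %): 2.50: 3.5, 3.6; 5.00: 6.4, 8.2; 8.00: 10.1, 13.0; 10.0: 8.0, 17.8; 12.0: 10.9, 22.4
- north (time / min: target / %, side product A / %): 1.00: 2.3, 2.2; 3.00: 9.8, 6.9; 6.00: 19.7, 12.7; 8.00: 21.7, 17.7; 12.0: 23.4, 22.9

(standard deviation of a reading: 1 percentage point)

- in percentages every species weighs as the starting material in it: one side product B counts as two
- the stated concentrations are those of everything mixed, before any reaction; amounts are the same in each set-up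
- steps that have been proposed: starting material + partner -> intermediate A; starting material + partner -> intermediate B; starting material + partner -> intermediate C; intermediate B -> target; intermediate C -> side product A; intermediate A <-> intermediate C; starting material + intermediate B -> side product B
- the feed brings no volume worth counting
- the earlier runs were made in a closed, stirred flask

- the set-up with the highest share of target in all that became target or side product A or side product B, at the outlet or at the end ("none" if the first two lie within 2 percentage points) (oak / cedar / larch / maple / none)
- share of target in all that became target or side product A or side product B, at the outlet or at the end, oak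
- share of target in all that became target or side product A or side product B, at the outlet or at the end, cedar
- share of target in all that became target or side product A or side product B, at the outlet or at the end, larch
- share of target in all that became target or side product A or side product B, at the outlet or at the end, maple

Divide the last reading of the north run by its time:

s = 22.9% / 12.0 min = 0.0191 min⁻¹

The north-west run, with a quarter of the partner, reads 0.0187 min⁻¹, about the same as the north run. The east run reads 0.0191 min⁻¹. Call s the side-A clock, the fraction of the charge that side product A gains per minute after mixing.

Target in the north run slows: read from these scattered points, it gains 0.0327 min⁻¹ up to 3.00 min, and 0.0151 min⁻¹ from there to 12.0 min, less than before. At 12.0 min the north readings of target and side product A differ by 0.5 percentage points, less than the scatter of one reading, so these readings do not tell which curve lies higher there.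

My own reckoning turns the clock on the new flasks. In cedar it runs the whole time:

s × 12 min = 22.9%

In larch, starting material arrives on average at 4.80 min, which leaves less time on the clock:

s × (12 min − 4.80 min) = 13.7%

So I expect less side product A in larch than in cedar. Side product B was never read, and it can lower the share but not raise it. The east reading at 8.00 min gives 49.0% before side product B is counted.

The forecast names larch as best, with 38% for oak, 44% for cedar, 46% for larch and 40% for maple, and adds “The larch edge is tentative”.

The flask gives 11.4% for oak, 33.9% for cedar, 38.9% for larch and 32.1% for maple, so larch is best.

    starting material + partner → intermediate A (k = 1.70 M⁻¹ s⁻¹)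
    starting material + partner → intermediate B (k = 0.890 M⁻¹ s⁻¹)
    starting material + partner → intermediate C (k = 0.0220 M⁻¹ s⁻¹)
    intermediate B → target (k = 0.00230 s⁻¹)
    intermediate C → side product A (k = 0.00240 s⁻¹)
    intermediate A ⇌ intermediate C (K = 0.420, k = 0.0140 s⁻¹)
    starting material + intermediate B → side product B (k = 2.20 M⁻¹ s⁻¹)

Larch holds 14.8% of side product A at 12.0 min against the clock's 13.7%, and its neighbour with 8.00 equiv of partner holds 15.7% against the same 13.7%. At cedar's charged concentrations, intermediate B has a half-life of 0.26 min toward side product B, far shorter than its 5.0 min toward target. Larch doses starting material, the limiting reagent, and at 4.87 min its intermediate B is used 2.6 times as fast toward target as toward side product B, which ends at 10.9% in larch, lower than the 14.8% in cedar.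

The readings were generated by integration for substances that don't exist; the scatter is artificial.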